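## Retrosynthetic overview

1. Target 27 ⇒ Schenck ene reaction (¹O₂) of the 7(11)-en-8-one diester 26 ⇒ two acylations of the 3α,4α-diol 22 ⇒ α-face dihydroxylation of (5R,10R)-eudesma-3,7(11)-dien-8-one 20.
2. 20 ⇒ open-chain, achiral enyne–silyloxydiene 17 by one gold(I)-catalysed cascade: bond C4–C5 closes ring A (C1–C5, C10) first, bond C9–C10 closes ring B (C5–C10) last.
3. Enabling feature: the C3=C4 alkene of ring A carrying CH₃-15 (latent 3,4-cis-diol) is the footprint of a but-2-ynyl terminus; the trans C5-H/C10-CH₃ fusion is that of an (E)-trisubstituted alkene; the C8 ketone one CH₂ (C9) from quaternary C10, with exocyclic C7=C11 (latent 7-OOH/isopropenyl), is that of a 2-silyloxy-1,3-diene. All fifteen carbons therefore lie in one chain C15–C4≡C3–C2–C1–C10(C14)=C5–C6–C7(=C11)–C8(O)=C9.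
4. 17 ⇒ acetylacetone (C7, C8, C9, C11, C12) + (E)-allylic bromide 10 ⇒ syn-carbocupration of ethyl but-2-ynoate by the copper reagent from pent-3-yn-1-ol.

Key step: step 9

Remark: eudesmane numbering (C1–C15) is used for all compounds, including the open-chain ones; [Au] in SMILES stands for the ligated gold(I) fragment.
Remark: the sense of induction of the chiral digold catalyst cannot be predicted with certainty; the ligand enantiomer that delivers (5R,10R)-20 is to be used.
Remark: short-lived species inside a single mechanistic event (oxyphosphonium salts, aluminium alkoxides, tetrahedral intermediates) are not numbered.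

## Route

Step 1
Reactants: 1 pent-3-yn-1-ol
Product: 2 5-bromopent-2-yne
Conditions: CBr4, PPh3, CH2Cl2, 0 °C to rt
Reagents that add atoms: carbon tetrabromide BrC(Br)(Br)Br
Why: Appel bromination of a primary alcohol (SN2 on the oxyphosphonium salt) should leave the internal alkyne untouched.

Step 2
Reactants: 2 5-bromopent-2-yne; 3 ethyl but-2-ynoate
Product: 7 ethyl (2E)-3-methyloct-2-en-6-ynoate, via pent-3-yn-1-ylmagnesium bromide 4 (not isolated), via pent-3-yn-1-ylcopper 5 (not isolated), via ethyl (2Z)-2-cuprio-3-methyloct-2-en-6-ynoate 6 (not isolated)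
Conditions: Mg, THF; CuBr·SMe2, −40 °C; 3, −78 °C; aq NH4Cl, −78 °C
Reagents that add atoms: none
Why: Syn-carbocupration of a ynoate by an alkylcopper reagent at −78 °C, with protonation of the alkenylcopper with retention, should fix the (E)-trisubstituted alkene that later becomes the trans ring fusion.

Step 3
Reactants: 7 ethyl (2E)-3-methyloct-2-en-6-ynoate
Product: 9 (2E)-3-methyloct-2-en-6-yn-1-ol, via (2E)-3-methyloct-2-en-6-ynal 8 (not isolated)
Conditions: DIBAL-H (2.2 equiv), CH2Cl2, −78 to 0 °C; Rochelle salt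
Reagents that add atoms: none
Why: DIBAL-H 1,2-reduction of an α,β-unsaturated ester to the allylic alcohol should not affect the alkyne or the alkene geometry.

Step 4
Reactants: 9 (2E)-3-methyloct-2-en-6-yn-1-ol
Product: 10 (2E)-1-bromo-3-methyloct-2-en-6-yne
Conditions: PBr3, Et2O, −10 °C
Reagents that add atoms: phosphorus tribromide BrP(Br)Br
Why: PBr3 bromination of a primary allylic alcohol at low temperature (as for geranyl bromide) should proceed without allylic transposition or E/Z loss.

Step 5
Reactants: 10 (2E)-1-bromo-3-methyloct-2-en-6-yne; 11 pentane-2,4-dione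
Product: 12 3-[(2E)-3-methyloct-2-en-6-yn-1-yl]pentane-2,4-dione
Conditions: K2CO3, acetone, rt
Reagents that add atoms: none
Why: C-alkylation of the soft acetylacetone enolate by a primary allylic bromide (SN2); the symmetric diketone makes the next two steps regiochemically unambiguous.

Step 6
Reactants: 12 3-[(2E)-3-methyloct-2-en-6-yn-1-yl]pentane-2,4-dione
Product: 14 4-oxo-3-[(2E)-3-methyloct-2-en-6-yn-1-yl]pent-2-en-2-yl trifluoromethanesulfonate (E/Z mixture at the enol double bond), via sodium 4-oxo-3-[(2E)-3-methyloct-2-en-6-yn-1-yl]pent-2-en-2-olate 13 (not isolated)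
Conditions: NaH, THF, 0 °C; PhNTf2, 0 °C to rt
Reagents that add atoms: N-phenylbis(trifluoromethanesulfonimide) O=S(=O)(N(c1ccccc1)S(=O)(=O)C(F)(F)F)C(F)(F)F
Why: O-triflation of a β-diketone enolate should give the vinylogous acyl triflate; the two carbonyls are equivalent and the enol geometry is irrelevant because the next step installs a second methyl.

Step 7
Reactants: 14 4-oxo-3-[(2E)-3-methyloct-2-en-6-yn-1-yl]pent-2-en-2-yl trifluoromethanesulfonate
Product: 15 (5E)-6-methyl-3-(propan-2-ylidene)undec-5-en-9-yn-2-one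
Conditions: Me2CuLi (from MeLi, CuI), THF/Et2O, −78 to −20 °C
Reagents that add atoms: lithium dimethylcuprate [Li+].C[Cu-]C (from methyllithium C[Li] and copper(I) iodide)
Why: Addition–elimination of a Gilman cuprate on a β-triflyloxy enone should give the tetrasubstituted α-isopropylidene methyl ketone, whose hindered enone resists further conjugate addition.

Step 8
Reactants: 15 (5E)-6-methyl-3-(propan-2-ylidene)undec-5-en-9-yn-2-one
Product: 17 tert-butyl(dimethyl){[(5E)-6-methyl-3-(propan-2-ylidene)undeca-1,5-dien-9-yn-2-yl]oxy}silane, via lithium (5E)-6-methyl-3-(propan-2-ylidene)undeca-1,5-dien-9-yn-2-olate 16 (not isolated)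
Conditions: LDA, THF, −78 °C; TBSOTf, −78 °C; Et3N quench
Reagents that add atoms: tert-butyldimethylsilyl trifluoromethanesulfonate CC(C)(C)[Si](C)(C)OS(=O)(=O)C(F)(F)F
Why: Kinetic α′-deprotonation of the methyl ketone (the α-carbon bears no hydrogen, as in mesityl oxide) and O-silylation should give the 2-silyloxy-1,3-diene.

Step 9
Reactants: 17 tert-butyl(dimethyl){[(5E)-6-methyl-3-(propan-2-ylidene)undeca-1,5-dien-9-yn-2-yl]oxy}silane
Product: 20 (4aR,8aR)-5,8a-dimethyl-3-(propan-2-ylidene)-3,4,4a,7,8,8a-hexahydronaphthalen-2(1H)-one [(5R,10R)-eudesma-3,7(11)-dien-8-one], via monocyclic vinylgold carbenium ion 18 (not isolated), via bicyclic vinylgold silyloxocarbenium ion 19 (not isolated)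
Conditions: (DTBM-MeO-BIPHEP)(AuCl)2 (3 mol %, ligand of the appropriate hand), AgSbF6 (3 mol %), i-PrOH (2 equiv), toluene, −20 °C to rt
Reagents that add atoms: none
Why: Proposed new method: cationic gold(I) π-activates the C3≡C4 alkyne, C5 of the (E)-C5=C10 alkene attacks C4 anti to gold (6-endo-dig, ring A closes first) to give the vinylgold/tertiary C10 carbenium species 18, and the terminal carbon C9 of the silyloxydiene then attacks C10 (6-endo-trig with respect to the enol ether, ring B closes last) to give the silyloxocarbenium ion 19, from which i-PrOH removes the silyl group and protodeaurates C3 to release 20 and the catalyst. The closest known reaction types are the gold(I)-catalysed 6-endo-dig double cyclisation of 1,5-enynes bearing a cation-stabilising substituent on the proximal alkene carbon (capture by O-, N- or π-nucleophiles), the enantioselective gold(I)–bisphosphine polyene cyclisation initiated at an alkyne, and the gold(I)-catalysed carbocyclisation of silyl enol ethers; capture of the enyne-derived cation by a silyloxydiene under enantiocontrol has not been shown. The trans relationship of C5-H and C10-CH3 should follow from stereospecific anti addition across the (E)-alkene through a chair-like transition state (Stork–Eschenmoser), so that only the alkene face, and with it the absolute configuration of both centres, is left to the chiral ligand. The step needs 6-endo over 5-exo attack on the alkyne (secured by the tertiary cation at C10 and the 1,5-enyne topology), C- over O-capture by the terminator (oxygen is silylated and C9 is an unhindered CH2, whereas attack through C11 would join two quaternary carbons), and capture faster than proton loss (intramolecular six-membered closure).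

Step 10
Reactants: 20 (5R,10R)-eudesma-3,7(11)-dien-8-one
Product: 22 (3R,4S,5R,10R)-3,4-dihydroxyeudesm-7(11)-en-8-one, via cyclic osmate(VI) ester 21 (not isolated)
Conditions: OsO4 (2 mol %), NMO, acetone/H2O, rt
Reagents that add atoms: osmium tetroxide O=[Os](=O)(=O)=O (catalytic oxygen carrier); N-methylmorpholine N-oxide C[N+]1([O-])CCOCC1; water O
Why: Upjohn dihydroxylation should touch only the electron-rich trisubstituted C3=C4 alkene (the tetrasubstituted enone alkene is inert) and add suprafacially from the α-face, opposite the axial C10 methyl, setting C3 and C4 as 3α-OH, 4α-OH, 4β-CH3.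

Step 11
Reactants: 22 (3R,4S,5R,10R)-3,4-dihydroxyeudesm-7(11)-en-8-one; 23 (2Z)-2-methylbut-2-enoic acid (angelic acid)
Product: 25 (3R,4S,5R,10R)-4-hydroxy-8-oxoeudesm-7(11)-en-3-yl (2Z)-2-methylbut-2-enoate, via angelic 2,4,6-trichlorobenzoic anhydride 24 (not isolated)
Conditions: 23, 2,4,6-trichlorobenzoyl chloride, Et3N, toluene, rt; then 22, 80 °C (no DMAP)
Reagents that add atoms: none
Why: Yamaguchi-type esterification through the preformed mixed anhydride without a nucleophilic catalyst should acylate the secondary 3-OH selectively (the tertiary 4-OH is inert) and preserve the (Z)-geometry of the angeloyl group.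

Step 12
Reactants: 25 (3R,4S,5R,10R)-4-hydroxy-8-oxoeudesm-7(11)-en-3-yl (2Z)-2-methylbut-2-enoate
Product: 26 (3R,4S,5R,10R)-4-acetoxy-8-oxoeudesm-7(11)-en-3-yl (2Z)-2-methylbut-2-enoate
Conditions: Ac2O, Sc(OTf)3 (5 mol %), MeCN, −20 to 0 °C
Reagents that add atoms: acetic anhydride CC(=O)OC(C)=O
Why: Lewis-acid-catalysed acylation with Ac2O should acetylate the hindered tertiary alcohol at low temperature, where elimination and angelate isomerisation are not expected; C4 keeps its configuration because only the O–H bond reacts.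

Step 13
Reactants: 26 (3R,4S,5R,10R)-4-acetoxy-8-oxoeudesm-7(11)-en-3-yl (2Z)-2-methylbut-2-enoate
Product: 27 (3R,4S,5R,7S,10R)-4-acetoxy-7-hydroperoxy-8-oxoeudesm-11-en-3-yl (2Z)-2-methylbut-2-enoate (CNP0360871.1)
Conditions: O2, tetraphenylporphyrin (cat.), visible light, CH2Cl2, −20 °C; no reductive work-up
Reagents that add atoms: dioxygen O=O (as singlet oxygen)
Why: Schenck ene reaction of singlet oxygen with an s-cis α-alkylidene ketone (pulegone-type precedent) should bond oxygen to C7 with abstraction of an isopropylidene methyl hydrogen and shift of the double bond to C11=C12; axial approach from the α-face, away from the β-methyl groups on C10 and C4, should set C7 as the 7α-hydroperoxide.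

## Compound list

1 | pent-3-yn-1-ol | CC#CCCO | starting material
2 | 5-bromopent-2-yne | CC#CCCBr | intermediate
3 | ethyl but-2-ynoate | CC#CC(=O)OCC | starting material
4 | pent-3-yn-1-ylmagnesium bromide (in situ) | CC#CCC[Mg]Br | intermediate
5 | pent-3-yn-1-ylcopper (in situ) | CC#CCC[Cu] | intermediate
6 | ethyl (2Z)-2-cuprio-3-methyloct-2-en-6-ynoate (in situ) | CCOC(=O)/C([Cu])=C(C)/CCC#CC | intermediate
7 | ethyl (2E)-3-methyloct-2-en-6-ynoate | CC#CCC/C(C)=C/C(=O)OCC | intermediate
8 | (2E)-3-methyloct-2-en-6-ynal (in situ) | CC#CCC/C(C)=C/C=O | intermediate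
9 | (2E)-3-methyloct-2-en-6-yn-1-ol | CC#CCC/C(C)=C/CO | intermediate
10 | (2E)-1-bromo-3-methyloct-2-en-6-yne | CC#CCC/C(C)=C/CBr | intermediate
11 | pentane-2,4-dione | CC(=O)CC(C)=O | starting material
12 | 3-[(2E)-3-methyloct-2-en-6-yn-1-yl]pentane-2,4-dione | CC#CCC/C(C)=C/CC(C(C)=O)C(C)=O | intermediate
13 | sodium 4-oxo-3-[(2E)-3-methyloct-2-en-6-yn-1-yl]pent-2-en-2-olate (in situ) | CC#CCC/C(C)=C/CC(C(C)=O)=C(C)[O-].[Na+] | intermediate
14 | 4-oxo-3-[(2E)-3-methyloct-2-en-6-yn-1-yl]pent-2-en-2-yl trifluoromethanesulfonate (E/Z mixture at the enol double bond) | CC#CCC/C(C)=C/CC(C(C)=O)=C(C)OS(=O)(=O)C(F)(F)F | intermediate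
15 | (5E)-6-methyl-3-(propan-2-ylidene)undec-5-en-9-yn-2-one | CC#CCC/C(C)=C/CC(C(C)=O)=C(C)C | intermediate
16 | lithium (5E)-6-methyl-3-(propan-2-ylidene)undeca-1,5-dien-9-yn-2-olate (in situ) | CC#CCC/C(C)=C/CC(=C(C)C)C(=C)[O-].[Li+] | intermediate
17 | tert-butyl(dimethyl){[(5E)-6-methyl-3-(propan-2-ylidene)undeca-1,5-dien-9-yn-2-yl]oxy}silane | CC#CCC/C(C)=C/CC(=C(C)C)C(=C)O[Si](C)(C)C(C)(C)C | intermediate
18 | monocyclic vinylgold carbenium ion, ring A closed, cation at C10 (in situ) | C=C(O[Si](C)(C)C(C)(C)C)C(=C(C)C)C[C@@H]1[C+](C)CCC([Au])=C1C | intermediate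
19 | bicyclic vinylgold silyloxocarbenium ion, rings A and B closed (in situ) | CC(C)=C1C[C@@H]2[C@](C)(CCC([Au])=C2C)CC1=[O+][Si](C)(C)C(C)(C)C | intermediate
20 | (4aR,8aR)-5,8a-dimethyl-3-(propan-2-ylidene)-3,4,4a,7,8,8a-hexahydronaphthalen-2(1H)-one [(5R,10R)-eudesma-3,7(11)-dien-8-one] | CC(C)=C1C[C@@H]2[C@](C)(CCC=C2C)CC1=O | intermediate
21 | cyclic osmate(VI) ester of the 3α,4α-diol (in situ) | CC(C)=C1C[C@@H]2[C@](C)(CC[C@@H](O[Os]3(=O)=O)[C@@]2(C)O3)CC1=O | intermediate
22 | (3R,4S,5R,10R)-3,4-dihydroxyeudesm-7(11)-en-8-one | CC(C)=C1C[C@@H]2[C@](C)(CC[C@@H](O)[C@@]2(C)O)CC1=O | intermediate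
23 | (2Z)-2-methylbut-2-enoic acid (angelic acid) | C/C=C(/C)C(=O)O | starting material
24 | (2Z)-2-methylbut-2-enoic 2,4,6-trichlorobenzoic anhydride (in situ) | C/C=C(/C)C(=O)OC(=O)c1c(Cl)cc(Cl)cc1Cl | intermediate
25 | (3R,4S,5R,10R)-4-hydroxy-8-oxoeudesm-7(11)-en-3-yl (2Z)-2-methylbut-2-enoate | CC(C)=C1C[C@@H]2[C@](C)(CC[C@@H](OC(=O)/C(C)=C\C)[C@@]2(C)O)CC1=O | intermediate
26 | (3R,4S,5R,10R)-4-acetoxy-8-oxoeudesm-7(11)-en-3-yl (2Z)-2-methylbut-2-enoate | CC(C)=C1C[C@@H]2[C@](C)(CC[C@@H](OC(=O)/C(C)=C\C)[C@@]2(C)OC(C)=O)CC1=O | intermediate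
27 | (3R,4S,5R,7S,10R)-4-acetoxy-7-hydroperoxy-8-oxoeudesm-11-en-3-yl (2Z)-2-methylbut-2-enoate | C=C(C)[C@@]1(OO)C[C@@H]2[C@](C)(CC[C@@H](OC(=O)/C(C)=C\C)[C@@]2(C)OC(C)=O)CC1=O | target

## Step count and risks

Total step count: 13. Longest linear sequence: 13 steps (from pent-3-yn-1-ol 1).

Steps most likely to fail:

**Step 9 (Proposed new method).** What may go wrong is insufficient enantiofacial discrimination by the two-coordinate gold centre, and, to a lesser degree, proton loss or protodesilylation before the second ring closes. The fallback gives up catalyst control and sets out from 17. The same cascade is run with the achiral catalyst [(JohnPhos)Au(NCMe)]SbF6 and i-PrOH in CH2Cl2 (the racemic form of the gold(I) 1,5-enyne polycyclisation), which should give 20 together with its mirror image, the (4aS,8aS)-dienone F1. The mixture is dihydroxylated as in step 10 to 22 and the enantiomeric diol F2. The secondary 3-OH is then esterified with (S)-O-methylmandelic acid (DCC, DMAP) to give the (S)-O-methylmandelate of 22 F3 and the diastereomeric (S)-O-methylmandelate of the enantiomeric diol F4, which are separated by chromatography or crystallisation. Methanolysis of F3 (K2CO3, MeOH) comes back to the route at 22.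

**Step 13.** What may go wrong is incomplete regiocontrol of the ene reaction (hydrogen abstraction from the ring methylene C6, which would place the hydroperoxide on C11) and partial attack from the β-face. The fallback sets out from 26 and fixes the site of oxygenation through an enol ether. Soft enolisation toward the γ-methyl (TMSOTf, Et3N, CH2Cl2, 0 °C; C9 is neopentyl and hindered) should give the trimethylsilyl dienol ether F5. Dye-sensitised photooxygenation at −78 °C, the silatropic ene reaction of silyl enol ethers known to give α-silylperoxy ketones, should place the peroxide on the enol ether carbon C7 only and give the 7-(trimethylsilylperoxy) ketone F6. Methanolysis (MeOH, rt) comes back to the route at 27.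

**Step 11.** What may go wrong is Z-to-E isomerisation of the angeloyl unit during activation and slow acylation of the hindered axial alcohol next to a quaternary carbon. The fallback sets out from 22 and builds the (Z)-alkene on the molecule. Esterification of the 3-OH with 2-[bis(2,2,2-trifluoroethoxy)phosphoryl]propanoic acid (DCC, DMAP) should give the phosphonopropionate F7. Still–Gennari olefination with acetaldehyde (KHMDS, 18-crown-6, THF, −78 °C) is Z-selective for α-methyl enoates and comes back to the route at 25.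

## Further compounds

F1 | step 9 | (4aS,8aS)-5,8a-dimethyl-3-(propan-2-ylidene)-3,4,4a,7,8,8a-hexahydronaphthalen-2(1H)-one (enantiomer of 20) | CC(C)=C1C[C@H]2[C@@](C)(CCC=C2C)CC1=O
F2 | step 9 | (3S,4R,5S,10S)-3,4-dihydroxyeudesm-7(11)-en-8-one (enantiomer of 22) | CC(C)=C1C[C@H]2[C@@](C)(CC[C@H](O)[C@]2(C)O)CC1=O
F3 | step 9 | (3R,4S,5R,10R)-4-hydroxy-8-oxoeudesm-7(11)-en-3-yl (2S)-2-methoxy-2-phenylacetate | CC(C)=C1C[C@@H]2[C@](C)(CC[C@@H](OC(=O)[C@@H](OC)c3ccccc3)[C@@]2(C)O)CC1=O
F4 | step 9 | (3S,4R,5S,10S)-4-hydroxy-8-oxoeudesm-7(11)-en-3-yl (2S)-2-methoxy-2-phenylacetate | CC(C)=C1C[C@H]2[C@@](C)(CC[C@H](OC(=O)[C@@H](OC)c3ccccc3)[C@]2(C)O)CC1=O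
F5 | step 13 | (3R,4S,5R,10R)-4-acetoxy-8-(trimethylsilyloxy)eudesma-7,11-dien-3-yl (2Z)-2-methylbut-2-enoate | C=C(C)C=1C[C@@H]2[C@](C)(CC[C@@H](OC(=O)/C(C)=C\C)[C@@]2(C)OC(C)=O)CC=1O[Si](C)(C)C
F6 | step 13 | (3R,4S,5R,7S,10R)-4-acetoxy-8-oxo-7-(trimethylsilylperoxy)eudesm-11-en-3-yl (2Z)-2-methylbut-2-enoate | C=C(C)[C@@]1(OO[Si](C)(C)C)C[C@@H]2[C@](C)(CC[C@@H](OC(=O)/C(C)=C\C)[C@@]2(C)OC(C)=O)CC1=O
F7 | step 11 | (3R,4S,5R,10R)-4-hydroxy-8-oxoeudesm-7(11)-en-3-yl 2-[bis(2,2,2-trifluoroethoxy)phosphoryl]propanoate (mixture at the phosphonate α-carbon) | CC(C)=C1C[C@@H]2[C@](C)(CC[C@@H](OC(=O)C(C)P(=O)(OCC(F)(F)F)OCC(F)(F)F)[C@@]2(C)O)CC1=O
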